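**Plan**
Retrosynthesis: the benzoate C–O bond and the C6–C7 oxirane are cut first, then the C1–isopropyl bond; ring B is contracted by cutting C6–C7 and C8–C9 (loss of the C7/C8 unit) to a cis-diquinane ketone, which is opened at C1–C10 (aldol) and C3–C4 (conjugate addition).
Enabling feature: in the seven-membered ring B the segment C9(O)–C8H2–C7(CH3)–C6 is an oxygenated carbon tied to C6 by a methyl-bearing two-carbon bridge, which is what but-2-ynoate leaves when inserted into the C6–C9 bond of a cyclopentanone enamine.
Forward: the cyclopentanone (C4, C5, C6, C9, C10) comes from 3-methylcyclopentenone, ring A is annulated by aldol condensation, and the ketone ring is then enlarged to ring B by enamine/ynoate (2+2) addition and ring opening.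
Stereochemistry: C4 from a copper-catalysed asymmetric conjugate addition; a C1–C10 oxirane, forced cis to the C4 methyl by the diquinane, blocks C10 during the ring expansion and then passes its configuration on.
Reductive opening gives the trans C10–H, the C1 oxygen steers an Evans–Tishchenko reduction to the 9α-alcohol, that alcohol directs the C6–C7 epoxidation, and isopropyl adds to the trans-fused C1 ketone anti to the angular methyl.

Key step: step 5

Remark 1: atom labels C1–C10 are those of the target carbocycle (C1 carbinol carbon, C4 methyl-bearing fusion carbon, C6/C7 oxirane carbons, C9 benzoate carbon, C10 fusion CH) and are used for every intermediate; ring A = C1–C2–C3–C4–C10, ring B = the ring holding C9; β is the face of the C4 methyl.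
Remark 2 (assumption): aldol 6 is drawn as its 1β-alcohol because that centre is lost by dehydration in the same flask; the β-dicarbonyl compounds 14 and 15 are drawn as enols.

**Step 1**
Reactants: 1 2-(2-bromoethyl)-1,3-dioxolane; 2 3-methylcyclopent-2-en-1-one
Product: 4 (R)-3-[2-(1,3-dioxolan-2-yl)ethyl]-3-methylcyclopentan-1-one, via Grignard reagent 3 (not isolated)
Conditions: Mg, THF, 25 °C; then Cu(OTf)2 (3 mol %), chiral imidazolinium carbene precursor (4 mol %), Et2O, −30 °C, slow addition of 2
Reagents that add atoms: none
Why: Copper-catalysed asymmetric conjugate addition of a Grignard reagent to a β-substituted cyclic enone, a known route to all-carbon quaternary centres; the chiral carbene–copper complex (enantiomer chosen for the R product) selects the enone face and sets C4.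

**Step 2**
Reactants: 4
Product: 7 (R)-5-methylbicyclo[3.3.0]oct-1(8)-en-2-one, via keto aldehyde 5 (not isolated), via cis-fused aldol 6 (not isolated)
Conditions: 2 M HCl, THF, 60 °C
Reagents that add atoms: none
Why: Acetal hydrolysis, 5-exo aldol addition of the ketone α-carbon C10 to the aldehyde and loss of water (aldol condensation, a known cyclopentannulation) should give the conjugated C9 ketone with the C10=C1 double bond; C4 is untouched.

**Step 3**
Reactants: 7
Product: 8 cis-fused 1β,10β-epoxy ketone (oxirane oxygen cis to the C4 methyl)
Conditions: 30% H2O2, NaOH (cat.), MeOH, 0 °C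
Reagents that add atoms: hydrogen peroxide, OO
Why: Weitz–Scheffer nucleophilic epoxidation; hydroperoxide addition at C1 is reversible and ring closure at C10 can only take place on the face of the angular methyl, since an oxirane on the other face would require a trans-fused bicyclo[3.3.0]octane, so C1 and C10 are set together.

**Step 4**
Reactants: 8; 9 pyrrolidine
Product: 10 pyrrolidine enamine (C6=C9) of epoxy ketone 8
Conditions: pyrrolidine (5 equiv), 4 Å molecular sieves, benzene, 80 °C; concentrated and used crude
Reagents that add atoms: none
Why: Dehydrative enamine formation from a ketone and a secondary amine; C10 carries no hydrogen, so the C6=C9 enamine is the only possible regioisomer and no β-elimination of the C1 oxygen can occur, while both oxirane carbons are shielded from substitution (C10 fully substituted, C1 attacked only from the concave face).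

**Step 5**
Reactants: 10; 11 methyl but-2-ynoate
Product: 13 ring-expanded dienamine ester (ring B: C6=C7(CH3)–C8(CO2CH3)=C9(pyrrolidinyl); 1β,10β-oxirane kept), via aminocyclobutene 12 (not isolated)
Conditions: 11 (2 equiv), toluene, 90 °C, sealed tube
Reagents that add atoms: none
Why: The enamine carbon C6 adds in Michael fashion to the methyl-bearing β-carbon (C7) of the ynoate, and the vinyl anion/iminium zwitterion closes by 4-exo-trig attack of C8 on C9 to the cis-fused aminocyclobutene 12, formally a stepwise thermal (2+2) cycloaddition. The push–pull substituted, strained bicyclo[3.2.0]heptene then opens by cleavage of the C6–C9 σ-bond (4π ring opening, in effect a retro-Mannich fragmentation), so the seven-membered ring arises by two-carbon ring enlargement and not by a ring-closing event. The closest known reaction type is the ring enlargement of cyclic ketone enamines with acetylenic esters, established for propiolates and acetylenedicarboxylates. No stereocentre is formed and C1, C4 and C10 are not involved. The step needs the C6 enamine regioisomer and attack at the alkyne β-carbon: the first is guaranteed because C10 is a fully substituted oxirane carbon, the second by the polarisation of the ynoate, and an aprotic medium keeps the zwitterion from being protonated before it closes.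

**Step 6**
Reactants: 13
Product: 14 β-keto ester (enol form: C9–OH, C8–CO2CH3)
Conditions: AcOH/H2O/THF (3:1:1), 45 °C
Reagents that add atoms: water, O
Why: Acid hydrolysis of a vinylogous carbamate (C8 protonation, iminium hydrolysis) should give the β-keto ester, resting as its chelated enol in conjugation with C6=C7; the non-nucleophilic weak acid spares the oxirane.

**Step 7**
Reactants: 14
Product: 16 1β,10β-epoxy-4β,7-dimethylbicyclo[5.3.0]dec-6-en-9-one (target numbering), via β-keto acid 15 (not isolated)
Conditions: LiOH, THF/MeOH/H2O, 25 °C; then AcOH to pH 5, 45 °C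
Reagents that add atoms: none
Why: Saponification and decarboxylation of a β-keto acid; the dienol released is protonated kinetically at C8 (α), which should keep C6=C7 out of conjugation, and C10 cannot enolise.

**Step 8**
Reactants: 16
Product: 17 trans-fused 1β-hydroxy-10α-H ketone
Conditions: SmI2 (2.5 equiv), THF/MeOH, −90 °C
Reagents that add atoms: none
Why: Reductive cleavage of the α-C–O bond of an α,β-epoxy ketone by SmI2 (ketyl, C10–O scission, enolate protonation); C1 keeps its β-oxygen and the enolate should be protonated at C10 on the α face, opposite the angular methyl and the samarium-bound C1 alkoxide, giving the trans fusion, which is also the hydrogen-bonded and more stable epimer.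

**Step 9**
Reactants: 17
Product: 18 1β-acetoxy-9α-hydroxy compound
Conditions: CH3CHO (6 equiv), SmI2 (0.3 equiv), THF, −10 °C
Reagents that add atoms: acetaldehyde, CC=O
Why: Evans–Tishchenko reduction; the samarium-bound hemiacetal formed from the C1 hydroxyl and acetaldehyde delivers hydride intramolecularly to the β face of the C9 carbonyl, setting the 9α (1,3-anti) alcohol and leaving C1 as its acetate, so the two oxygens are differentiated.

**Step 10**
Reactants: 18
Product: 19 1β-acetoxy-9α-(tert-butyldimethylsilyloxy) compound
Conditions: TBSOTf, 2,6-lutidine, CH2Cl2, −78 → 0 °C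
Reagents that add atoms: tert-butyldimethylsilyl trifluoromethanesulfonate, CC(C)(C)[Si](C)(C)OS(=O)(=O)C(F)(F)F
Why: Silyl ether formation at the only free hydroxyl with a silyl triflate and a hindered base; standard protection.

**Step 11**
Reactants: 19
Product: 20 1β-hydroxy-9α-(tert-butyldimethylsilyloxy) compound
Conditions: K2CO3, MeOH, 25 °C
Reagents that add atoms: none
Why: Base-catalysed methanolysis (transesterification) of the acetate; the silyl ether and the alkene are inert and no carbonyl is present to enolise.

**Step 12**
Reactants: 20
Product: 21 trans-fused 9α-(tert-butyldimethylsilyloxy) C1 ketone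
Conditions: Dess–Martin periodinane, CH2Cl2, 0 → 25 °C
Reagents that add atoms: none
Why: Dess–Martin oxidation of a secondary alcohol; the non-basic medium should leave the C10–H (α to the new ketone, β to the silyloxy group) unepimerised and the silyloxy group in place.

**Step 13**
Reactants: 21
Product: 22 1β-hydroxy-1α-isopropyl-9α-(tert-butyldimethylsilyloxy) compound
Conditions: i-PrMgCl, CeCl3, THF, −78 °C
Reagents that add atoms: isopropylmagnesium chloride, CC(C)[Mg]Cl
Why: 1,2-Addition of an organocerium reagent, whose low basicity suppresses enolisation, β-elimination and hydride transfer; the nucleophile should enter the trans-fused cyclopentanone from the α face, past the axial C10–H and anti to the 1,3-related angular methyl, placing hydroxyl β and isopropyl α at C1.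

**Step 14**
Reactants: 22
Product: 23 1β,9α-diol
Conditions: Bu4NF, THF, 25 °C
Reagents that add atoms: none
Why: Fluoride-induced cleavage of the silyl ether.

**Step 15**
Reactants: 23
Product: 24 6α,7α-epoxy-1β,9α-diol
Conditions: VO(acac)2 (5 mol %), t-BuOOH, CH2Cl2, 0 °C
Reagents that add atoms: tert-butyl hydroperoxide, CC(C)(C)OO
Why: Hydroxyl-directed epoxidation of a homoallylic alcohol; the vanadium alkoxide of the 9α-hydroxyl delivers oxygen to the same (α) face of C6=C7, setting C6 and C7, while the tertiary C1 hydroxyl is remote and on the other face.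

**Step 16**
Reactants: 24
Product: 25 target compound (9α-benzoate)
Conditions: BzCl, pyridine, DMAP (cat.), CH2Cl2, 0 → 25 °C
Reagents that add atoms: benzoyl chloride, O=C(Cl)c1ccccc1
Why: Acylation of the secondary alcohol under nucleophilic catalysis; the tertiary hydroxyl does not react under these conditions and the oxirane is stable to the buffered medium.

**Compound list**
1 | 2-(2-bromoethyl)-1,3-dioxolane | BrCCC1OCCO1 | starting material
2 | 3-methylcyclopent-2-en-1-one | CC1=CC(=O)CC1 | starting material
3 | [2-(1,3-dioxolan-2-yl)ethyl]magnesium bromide | Br[Mg]CCC1OCCO1 | intermediate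
4 | (R)-3-[2-(1,3-dioxolan-2-yl)ethyl]-3-methylcyclopentan-1-one | O=C1CC[C@@](C)(CCC2OCCO2)C1 | intermediate
5 | (R)-3-(1-methyl-3-oxocyclopentyl)propanal | O=C1CC[C@@](C)(CCC=O)C1 | intermediate
6 | cis-fused aldol, 1β-hydroxy-4β-methyl diquinane with C9 ketone (8-hydroxy-5-methyl-cis-bicyclo[3.3.0]octan-2-one) | O[C@H]1CC[C@]2(C)CCC(=O)[C@@H]21 | intermediate
7 | (R)-5-methylbicyclo[3.3.0]oct-1(8)-en-2-one (C9 ketone, C10=C1 alkene) | O=C1CC[C@@]2(C)CCC=C12 | intermediate
8 | cis-fused 1β,10β-epoxy-4β-methyl diquinane C9 ketone | [C@H]12CC[C@]3(C)CCC(=O)[C@]13O2 | intermediate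
9 | pyrrolidine | C1CCNC1 | starting material
10 | 9-(pyrrolidin-1-yl) C6=C9 enamine of 8 | [C@H]12CC[C@]3(C)CC=C(N4CCCC4)[C@]13O2 | intermediate
11 | methyl but-2-ynoate | CC#CC(=O)OC | starting material
12 | aminocyclobutene: C6–C7(CH3)=C8(CO2CH3)–C9(pyrrolidinyl) ring cis-fused on the β face of ring B of 10 | [C@H]12CC[C@]3(C)C[C@H]4C(C)=C(C(=O)OC)[C@@]4(N5CCCC5)[C@]13O2 | intermediate
13 | ring-expanded dienamine ester: 1β,10β-epoxy-4β,7-dimethyl-8-(methoxycarbonyl)-9-(pyrrolidin-1-yl)bicyclo[5.3.0]deca-6,8-diene | [C@H]12CC[C@]3(C)CC=C(C)C(C(=O)OC)=C(N4CCCC4)[C@]13O2 | intermediate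
14 | β-keto ester of 13 (enol form, C9–OH) | [C@H]12CC[C@]3(C)CC=C(C)C(C(=O)OC)=C(O)[C@]13O2 | intermediate
15 | β-keto acid (enol form) | [C@H]12CC[C@]3(C)CC=C(C)C(C(=O)O)=C(O)[C@]13O2 | intermediate
16 | 1β,10β-epoxy-4β,7-dimethylbicyclo[5.3.0]dec-6-en-9-one | [C@H]12CC[C@]3(C)CC=C(C)CC(=O)[C@]13O2 | intermediate
17 | trans-fused 1β-hydroxy-4β,7-dimethyl-10α-H-bicyclo[5.3.0]dec-6-en-9-one | O[C@H]1CC[C@]2(C)CC=C(C)CC(=O)[C@H]21 | intermediate
18 | 1β-acetoxy-9α-hydroxy trans-fused dec-6-ene | CC(=O)O[C@H]1CC[C@]2(C)CC=C(C)C[C@H](O)[C@H]21 | intermediate
19 | 1β-acetoxy-9α-(tert-butyldimethylsilyloxy) compound | CC(=O)O[C@H]1CC[C@]2(C)CC=C(C)C[C@H](O[Si](C)(C)C(C)(C)C)[C@H]21 | intermediate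
20 | 1β-hydroxy-9α-(tert-butyldimethylsilyloxy) compound | O[C@H]1CC[C@]2(C)CC=C(C)C[C@H](O[Si](C)(C)C(C)(C)C)[C@H]21 | intermediate
21 | trans-fused 9α-(tert-butyldimethylsilyloxy)-4β,7-dimethylbicyclo[5.3.0]dec-6-en-1-one | O=C1CC[C@]2(C)CC=C(C)C[C@H](O[Si](C)(C)C(C)(C)C)[C@H]21 | intermediate
22 | 1β-hydroxy-1α-isopropyl-9α-(tert-butyldimethylsilyloxy) compound | CC(C)[C@]1(O)CC[C@]2(C)CC=C(C)C[C@H](O[Si](C)(C)C(C)(C)C)[C@H]21 | intermediate
23 | 1α-isopropyl-4β,7-dimethyl trans-fused bicyclo[5.3.0]dec-6-ene-1β,9α-diol | CC(C)[C@]1(O)CC[C@]2(C)CC=C(C)C[C@H](O)[C@H]21 | intermediate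
24 | 6α,7α-epoxy-1β,9α-diol | CC(C)[C@]1(O)CC[C@]2(C)C[C@@H]3O[C@]3(C)C[C@H](O)[C@H]21 | intermediate
25 | target: 6α,7α-epoxy-1β-hydroxy-1α-isopropyl-4β,7-dimethyl trans-fused bicyclo[5.3.0]decan-9α-yl benzoate | CC(C)[C@]1(O)CC[C@]2(C)C[C@@H]3O[C@]3(C)C[C@H](OC(=O)c3ccccc3)[C@H]21 | target

**Step count and risks**
Total step count: 16. Longest linear sequence: 16 steps (1 and 2 to 25); 9 and 11 enter as single building blocks.

Steps most likely to fail:

1. Step 5. The hindered enamine may react sluggishly with the β-methyl ynoate, or the dipolar adduct may be protonated before it closes to the cyclobutene, so that only a Michael adduct forms. The fallback changes the acceptor group. It sets out from 10, which is treated with 1-(phenylsulfonyl)prop-1-yne in toluene at 25–60 °C; the far more electrophilic alkynyl sulfone should give the ring-expanded dienamine sulfone F1 by the same addition, closure and ring opening. Aqueous acetic acid hydrolyses it to the β-keto sulfone F2. SmI2 (excess) in THF/MeOH at −78 °C then removes the sulfonyl group and opens the oxirane in the same flask, and the route is rejoined at 17.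

2. Step 8. The samarium enolate may be protonated at C10 from the β face (internal delivery from samarium-bound methanol), giving the cis-fused epimer, or the ketone may be over-reduced. The fallback replaces protonation by a stereospecific hydride transfer. It sets out from 16, which is converted with TBSOTf/Et3N into the silyl dienol ether F3, an alkenyl oxirane. Palladium-catalysed formate hydrogenolysis (Pd2(dba)3, PBu3, HCO2H, Et3N, THF) ionises the C10–O bond and delivers hydride to C10 from the face opposite the departing oxygen, giving the trans-fused hydroxy silyl dienol ether F4. HF·pyridine at low temperature cleaves the enol ether with kinetic protonation at C8, and the route is rejoined at 17.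

3. Step 13. The isopropyl reagent may act as a hydride donor (reduction of the ketone) or as a base (enolisation at C10 followed by loss of the silyloxy group). The fallback sets out from 21 and uses isopropenylmagnesium bromide with CeCl3, which has no β-hydrogen to transfer, to give the isopropenyl carbinol F5 with the same facial preference. Hydrogenation with RhCl(PPh3)3 and H2 in benzene then saturates the 1,1-disubstituted alkene in preference to the trisubstituted C6=C7 bond, and the route is rejoined at 22.

**Further compounds**
F1 | step 5 | ring-expanded dienamine sulfone (8-phenylsulfonyl analogue of 13) | [C@H]12CC[C@]3(C)CC=C(C)C(S(=O)(=O)c4ccccc4)=C(N5CCCC5)[C@]13O2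
F2 | step 5 | β-keto sulfone (enol form; 8-phenylsulfonyl analogue of 14) | [C@H]12CC[C@]3(C)CC=C(C)C(S(=O)(=O)c4ccccc4)=C(O)[C@]13O2
F3 | step 8 | silyl dienol ether of 16: 9-(tert-butyldimethylsilyloxy)-1β,10β-epoxy-4β,7-dimethylbicyclo[5.3.0]deca-6,8-diene | [C@H]12CC[C@]3(C)CC=C(C)C=C(O[Si](C)(C)C(C)(C)C)[C@]13O2
F4 | step 8 | trans-fused 1β-hydroxy-10α-H silyl dienol ether | O[C@H]1CC[C@]2(C)CC=C(C)C=C(O[Si](C)(C)C(C)(C)C)[C@H]21
F5 | step 13 | 1β-hydroxy-1α-isopropenyl-9α-(tert-butyldimethylsilyloxy) compound | C=C(C)[C@]1(O)CC[C@]2(C)CC=C(C)C[C@H](O[Si](C)(C)C(C)(C)C)[C@H]21
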